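**Retrosynthetic overview**
1. Target 33 comes from allyl ester 32. Before that: acylation of O8 in hydroxy ester 24 with acid 28 (from L-threonate), allylic hydroxylation of the C5 isopropenyl group at C15, and mild unmasking.
2. Hydroxy ester 24 comes from the cis-fused 12,8-γ-lactone 18/22, a temporary ring that is α-methylenated and then opened. The lactone comes from cyclohexanone 16.
3. Enabling feature: in the carbocycle C5–C10 the only CH2 (C9) joins oxygen-bearing C8 to quaternary C10, which carries CH3 and the C1=C2 vinyl group. C8(=O)–C9–C10–C1=C2 is therefore a γ,δ-unsaturated ketone (Claisen retron). Reconnecting C2 to the oxygen on C8 gives the eight-membered 2-methyleneoxocine 15, which contracts by two atoms to 16.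
4. Oxocine 15 comes from oxocinone 14, and 14 from triene ester 13 by group-selective ring-closing metathesis. C6 is set by asymmetric pentadienylboration of 2 with diene 1, and C7 by Fráter–Seebach alkylation.
5. Ring order: eight-membered lactone (step 7), six-membered carbocycle (step 9), γ-lactone (step 10, opened in step 12).

Key step: step 9

Remark: elemane numbering is used (ring C5–C10; C1=C2 and C14H3 on C10; C4(=C3)C15 on C5; C11(=C13)C12 on C7). With the ring drawn so that C10→C9→C8→C7→C6→C5 runs clockwise, β points to the viewer, and the target is 10β-CH3, 10α-vinyl, 5β-H, 6β-OH, 7α-H, 8β-acyloxy, 3'R.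
Assumption: the free γ-hydroxy acid 33 is handled near pH 5 and below room temperature, where lactonisation onto O6 should be slow.

**Step 1**
Reactants: 1 2,4-dimethylpenta-1,3-diene; 2 3-[(tert-butyldimethylsilyl)oxy]propanal
Product: 6 (3R)-1-[(tert-butyldimethylsilyl)oxy]-5-methyl-4-(prop-1-en-2-yl)hex-5-en-3-ol, via potassium dienide 3 (not isolated), via dienylborane 4 (not isolated), via borinate 5 (not isolated)
Conditions: nBuLi, KOtBu, THF, −78 → −40 °C; (−)-Ipc2BCl (from (+)-α-pinene), −78 °C; 2, −78 °C; NaOH, H2O2, 0 °C → rt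
Reagents that add atoms: none
Why: Brown-type asymmetric allylboration, in which boron sits on the CH2 terminus and the central dienyl carbon is transferred through a closed chair transition state to give the bis(isopropenyl)methine C5 (not yet a stereocentre), while the isopinocampheyl groups select one aldehyde face and set (R)-C6.

**Step 2**
Reactants: 6 (3R)-1-[(tert-butyldimethylsilyl)oxy]-5-methyl-4-(prop-1-en-2-yl)hex-5-en-3-ol
Product: 7 (3R)-5-methyl-4-(prop-1-en-2-yl)hex-5-ene-1,3-diol
Conditions: camphorsulfonic acid (cat.), MeOH, 0 °C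
Reagents that add atoms: none
Why: Acid-catalysed methanolysis removes the unhindered primary silyl ether and should leave the alkenes and C6 untouched.

**Step 3**
Reactants: 7 (3R)-5-methyl-4-(prop-1-en-2-yl)hex-5-ene-1,3-diol
Product: 9 (3R)-3-hydroxy-5-methyl-4-(prop-1-en-2-yl)hex-5-enoic acid, via hydroxy aldehyde 8 (not isolated)
Conditions: TEMPO (cat.), PhI(OAc)2, MeCN–H2O, 0 °C → rt
Reagents that add atoms: water, O
Why: Oxoammonium (TEMPO) oxidation selects the primary alcohol and carries it through the aldehyde hydrate to the acid without touching the hindered C6 hydroxyl or the alkenes.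

**Step 4**
Reactants: 9 (3R)-3-hydroxy-5-methyl-4-(prop-1-en-2-yl)hex-5-enoic acid
Product: 10 allyl (3R)-3-hydroxy-5-methyl-4-(prop-1-en-2-yl)hex-5-enoate
Conditions: allyl bromide, KHCO3, DMF, rt
Reagents that add atoms: allyl bromide, C=CCBr
Why: SN2 alkylation of the carboxylate installs the allyl ester that later supplies the ring oxygen, C2 and C1 of the eight-membered ring.

**Step 5**
Reactants: 10 allyl (3R)-3-hydroxy-5-methyl-4-(prop-1-en-2-yl)hex-5-enoate
Product: 12 1-allyl 4-tert-butyl (2S)-2-[(1S)-1-hydroxy-3-methyl-2-(prop-1-en-2-yl)but-3-en-1-yl]butanedioate, via dilithio dianion 11 (not isolated)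
Conditions: LiN(iPr)2 (2.2 equiv), THF, −78 → −45 °C; BrCH2CO2tBu, DMPU, −78 → −45 °C; AcOH quench
Reagents that add atoms: tert-butyl bromoacetate, CC(C)(C)OC(=O)CBr
Why: Fráter–Seebach alkylation, in which the chelated alkoxide–enolate is attacked anti to the bulky C5 branch so that C7 is set anti to the C6 oxygen, at a temperature below that at which an allyl ester enolate undergoes its own [3,3] shift.

**Step 6**
Reactants: 12 1-allyl 4-tert-butyl (2S)-2-[(1S)-1-hydroxy-3-methyl-2-(prop-1-en-2-yl)but-3-en-1-yl]butanedioate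
Product: 13 1-allyl 4-tert-butyl (2S)-2-[(1S)-3-methyl-2-(prop-1-en-2-yl)-1-(triethylsilyloxy)but-3-en-1-yl]butanedioate
Conditions: Et3SiOTf, 2,6-lutidine, CH2Cl2, −78 °C
Reagents that add atoms: triethylsilyl triflate, CC[Si](CC)(CC)OS(=O)(=O)C(F)(F)F
Why: Silylation with the triflate caps the hindered C6 hydroxyl, which blocks lactonisation onto C12, and the low temperature spares the tert-butyl ester.

**Step 7**
Reactants: 13 1-allyl 4-tert-butyl (2S)-2-[(1S)-3-methyl-2-(prop-1-en-2-yl)-1-(triethylsilyloxy)but-3-en-1-yl]butanedioate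
Product: 14 tert-butyl 2-[(3S,4S,5R,6Z)-6-methyl-2-oxo-5-(prop-1-en-2-yl)-4-(triethylsilyloxy)-3,4,5,8-tetrahydro-2H-oxocin-3-yl]acetate
Conditions: second-generation Grubbs catalyst (H2IMes)(PCy3)Cl2Ru=CHPh (10 mol %), toluene (1 mM), 80 °C, argon sparge
Reagents that add atoms: none
Why: Diastereotopic-group-selective ring-closing metathesis, in which the alkylidene formed at the allyl terminus closes onto the isopropenyl group that leaves the spectator isopropenyl and the OSiEt3 group trans and pseudo-equatorial (this sets C5), while the ring size enforces the Z alkene.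

**Step 8**
Reactants: 14 tert-butyl 2-[(3S,4S,5R,6Z)-6-methyl-2-oxo-5-(prop-1-en-2-yl)-4-(triethylsilyloxy)-3,4,5,8-tetrahydro-2H-oxocin-3-yl]acetate
Product: 15 tert-butyl 2-[(3S,4S,5R,6Z)-6-methyl-2-methylidene-5-(prop-1-en-2-yl)-4-(triethylsilyloxy)-3,4,5,8-tetrahydro-2H-oxocin-3-yl]acetate
Conditions: Cp2Ti(μ-Cl)(μ-CH2)AlMe2 (1.1 equiv), pyridine, THF–toluene, −40 → 0 °C; aq NaOH; basic alumina
Reagents that add atoms: Cp2Ti(μ-Cl)(μ-CH2)AlMe2, C=[Ti](C1C=CC=C1)C1C=CC=C1.C[Al](C)Cl
Why: Tebbe methylenation, in which the titanium methylidene should convert the strained s-cis lactone carbonyl faster than the hindered tert-butyl ester, and pyridine binds the aluminium so that no Lewis-acid-induced rearrangement releases a ketone while reagent is still present.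

**Step 9**
Reactants: 15 tert-butyl 2-[(3S,4S,5R,6Z)-6-methyl-2-methylidene-5-(prop-1-en-2-yl)-4-(triethylsilyloxy)-3,4,5,8-tetrahydro-2H-oxocin-3-yl]acetate
Product: 16 tert-butyl 2-[(1S,2S,3R,4S)-4-ethenyl-4-methyl-6-oxo-3-(prop-1-en-2-yl)-2-(triethylsilyloxy)cyclohexyl]acetate
Conditions: toluene, BHT (trace), base-washed glass, 110–130 °C
Reagents that add atoms: none
Why: Proposed new method: the exocyclic enol ether C9=C8–O and the endocyclic Z-allyl unit O–C2–C1=C10 form one allyl vinyl ether, and a concerted suprafacial [3,3]-sigmatropic (Claisen) shift breaks O–C2 and makes C9–C10, so the eight-membered ring (O, C2, C1, C10, C5, C6, C7, C8) contracts by two atoms to the carbocycle C8–C9–C10–C5–C6–C7, C1=C2 is expelled as the vinyl group and C8 becomes the ketone. The closest known reaction types are the methylenation/Claisen sequence that expands 2-methylene-6-vinyltetrahydropyrans to cyclooct-4-enones and the ring-contracting ester-enolate Claisen rearrangement of macrolactone ketene acetals, and the new element is the topology in which only the vinyl-ether methylene lies outside a medium ring. The six-membered ring closes transannularly, C9 onto C10 (exo with respect to C10=C1), through a chair–chair, bicyclo[3.3.1]nonane-like transition state that a Z ring alkene reaches easily because the tether carbon C5 occupies the inside position of the allyl terminus. The one new stereocentre, quaternary C10, is controlled by C5 and C6: isopropenyl and OSiEt3 sit equatorial on the forming chair and the C7 side chain sits axial (which relieves A(1,3) strain with the C9 methylene), so C1 must be axial and CH3 equatorial, which gives vinyl cis to isopropenyl, whereas the flipped array would drive OSiEt3 into the O–C2–C1 bridge. The step needs [3,3] shift to win over acid-catalysed migration of the exocyclic double bond into the ring and over epimerisation at C7, and this is secured by neutral base-washed conditions. Formation of C=O and loss of medium-ring strain should make the event irreversible.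

**Step 10**
Reactants: 16 tert-butyl 2-[(1S,2S,3R,4S)-4-ethenyl-4-methyl-6-oxo-3-(prop-1-en-2-yl)-2-(triethylsilyloxy)cyclohexyl]acetate
Product: 18 cis-fused γ-lactone 6β-(triethylsilyloxy)-5βH,7αH,8αH-elema-1,3-dien-12,8-olide, via hydroxy ester 17 (not isolated)
Conditions: SmI2, H2O, THF, 0 °C; then KOtBu (cat.), THF, 0 °C
Reagents that add atoms: none
Why: Single-electron ketone reduction (SmI2–H2O) should give the thermodynamically preferred equatorial 8β-oxygen although axial groups flank both faces, and this oxygen, cis to the axial C7 side chain, closes the γ-lactone by acyl substitution on the tert-butyl ester.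

**Step 11**
Reactants: 18 cis-fused γ-lactone 6β-(triethylsilyloxy)-5βH,7αH,8αH-elema-1,3-dien-12,8-olide
Product: 22 α-methylene lactone 6β-(triethylsilyloxy)-5βH,7αH,8αH-elema-1,3,11(13)-trien-12,8-olide, via lithium enolate 19 (not isolated), via Mannich base 20 (not isolated), via ammonium iodide 21 (not isolated)
Conditions: LiN(iPr)2, THF, −78 °C; CH2=NMe2+ I−, −78 °C → rt; MeI, MeOH, rt; DBU, CH2Cl2, rt
Reagents that add atoms: N,N-dimethylmethyleneiminium iodide, C=[N+](C)C.[I-]
Why: Lactone α-methylenation by a Mannich reaction with Eschenmoser's salt on the convex face, N-methylation and β-elimination, in which the transient C11 centre is erased and C7 is not acidic.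

**Step 12**
Reactants: 22 α-methylene lactone 6β-(triethylsilyloxy)-5βH,7αH,8αH-elema-1,3,11(13)-trien-12,8-olide
Product: 24 allyl 8β-hydroxy-6β-(triethylsilyloxy)-5βH,7αH-elema-1,3,11(13)-trien-12-oate, via lithium carboxylate 23 (not isolated)
Conditions: LiOH, THF–H2O, 0 °C → rt; evaporation; allyl bromide, DMF, 0 °C
Reagents that add atoms: lithium hydroxide, [Li+].[OH-]; allyl bromide, C=CCBr
Why: Saponification by acyl–oxygen cleavage keeps C8 intact, and SN2 alkylation of the carboxylate traps the open form as a conjugated ester that should relactonise only slowly.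

**Step 13**
Reactants: 25 methyl (2R)-2-[(4S)-2,2-dimethyl-1,3-dioxolan-4-yl]-2-hydroxyacetate (methyl 3,4-O-isopropylidene-L-threonate)
Product: 26 methyl 2-[(4S)-2,2-dimethyl-1,3-dioxolan-4-yl]-2-oxoacetate
Conditions: Dess–Martin periodinane, CH2Cl2, 0 °C → rt
Reagents that add atoms: none
Why: Dess–Martin oxidation gives the α-keto ester under nearly neutral conditions that should not enolise the dioxolane stereocentre.

**Step 14**
Reactants: 26 methyl 2-[(4S)-2,2-dimethyl-1,3-dioxolan-4-yl]-2-oxoacetate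
Product: 27 methyl 2-[(4R)-2,2-dimethyl-1,3-dioxolan-4-yl]prop-2-enoate
Conditions: Ph3PCH3Br, KN(SiMe3)2, THF, 0 °C; then 26, −78 → 0 °C
Reagents that add atoms: methyltriphenylphosphonium bromide, C[P+](c1ccccc1)(c1ccccc1)c1ccccc1.[Br-]
Why: Wittig methylenation, in which the very electrophilic keto carbonyl reacts at low temperature before enolisation can erode the stereocentre (same spatial arrangement, and the descriptor changes to R only through the priority rules).

**Step 15**
Reactants: 27 methyl 2-[(4R)-2,2-dimethyl-1,3-dioxolan-4-yl]prop-2-enoate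
Product: 28 2-[(4R)-2,2-dimethyl-1,3-dioxolan-4-yl]prop-2-enoic acid
Conditions: LiOH, THF–H2O, 0 °C; then 1 M HCl to pH 3
Reagents that add atoms: lithium hydroxide, [Li+].[OH-]
Why: Saponification of the unhindered methyl ester leaves the acetonide and the non-acidic stereocentre untouched.

**Step 16**
Reactants: 24 allyl 8β-hydroxy-6β-(triethylsilyloxy)-5βH,7αH-elema-1,3,11(13)-trien-12-oate; 28 2-[(4R)-2,2-dimethyl-1,3-dioxolan-4-yl]prop-2-enoic acid
Product: 30 allyl 8β-{2-[(4R)-2,2-dimethyl-1,3-dioxolan-4-yl]acryloyloxy}-6β-(triethylsilyloxy)-5βH,7αH-elema-1,3,11(13)-trien-12-oate, via mixed anhydride 29 (not isolated)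
Conditions: 2,4,6-trichlorobenzoyl chloride, Et3N, toluene, rt; then 24, DMAP, 0 °C → rt
Reagents that add atoms: none
Why: Yamaguchi esterification acylates the only free hydroxyl (equatorial O8, next to the C9 methylene) with retention at C8, and should outrun attack of O8 on the poorly electrophilic conjugated allyl ester.

**Step 17**
Reactants: 30 allyl 8β-{2-[(4R)-2,2-dimethyl-1,3-dioxolan-4-yl]acryloyloxy}-6β-(triethylsilyloxy)-5βH,7αH-elema-1,3,11(13)-trien-12-oate
Product: 31 allyl 8β-{2-[(4R)-2,2-dimethyl-1,3-dioxolan-4-yl]acryloyloxy}-15-hydroxy-6β-(triethylsilyloxy)-5βH,7αH-elema-1,3,11(13)-trien-12-oate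
Conditions: SeO2 (cat.), tBuOOH, CH2Cl2, 0 °C → rt
Reagents that add atoms: tert-butyl hydroperoxide, CC(C)(C)OO
Why: Selenium dioxide allylic oxidation (ene reaction, then [2,3] shift) addresses the only electron-rich 1,1-disubstituted alkene that has allylic hydrogens, and its CH3 group is far more accessible than the C5–H flanked by quaternary C10.

**Step 18**
Reactants: 31 allyl 8β-{2-[(4R)-2,2-dimethyl-1,3-dioxolan-4-yl]acryloyloxy}-15-hydroxy-6β-(triethylsilyloxy)-5βH,7αH-elema-1,3,11(13)-trien-12-oate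
Product: 32 allyl 8β-[(3R)-3,4-dihydroxy-2-methylidenebutanoyloxy]-6β,15-dihydroxy-5βH,7αH-elema-1,3,11(13)-trien-12-oate
Conditions: AcOH–THF–H2O, 40 °C
Reagents that add atoms: none
Why: Mild acid hydrolysis cleaves the terminal acetonide and the triethylsilyl ether in one operation while all three esters stay in place and C12 is still masked against lactonisation.

**Step 19**
Reactants: 32 allyl 8β-[(3R)-3,4-dihydroxy-2-methylidenebutanoyloxy]-6β,15-dihydroxy-5βH,7αH-elema-1,3,11(13)-trien-12-oate
Product: 33 8β-[(3R)-3,4-dihydroxy-2-methylidenebutanoyloxy]-6β,15-dihydroxy-5βH,7αH-elema-1,3,11(13)-trien-12-oic acid (CNP0348657.6)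
Conditions: Pd(PPh3)4 (5 mol %), dimedone, THF, rt; reverse-phase purification near pH 5
Reagents that add atoms: none
Why: Tsuji–Trost deallylation with zerovalent palladium and a carbon scavenger frees the acid under neutral conditions that avoid acyl migration, amine addition to the acrylates and lactonisation.

**Compound list**
1 | 2,4-dimethylpenta-1,3-diene | CC(C)=CC(C)=C | starting material
2 | 3-[(tert-butyldimethylsilyl)oxy]propanal | CC(C)(C)[Si](C)(C)OCCC=O | starting material
3 | potassium 2,4-dimethylpentadienide | [K+].[CH2-]C(C)=CC(C)=C | intermediate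
4 | (2,4-dimethylpenta-2,4-dien-1-yl)diisopinocampheylborane (internal alkene geometry inconsequential) | C=C(C)C=C(C)CB([C@@H]1C[C@@H]2C[C@H]([C@H]1C)C2(C)C)[C@@H]1C[C@@H]2C[C@H]([C@H]1C)C2(C)C | intermediate
5 | diisopinocampheylborinate of 6 | CC(C)(C)[Si](C)(C)OCC[C@@H](OB([C@@H]1C[C@@H]2C[C@H]([C@H]1C)C2(C)C)[C@@H]1C[C@@H]2C[C@H]([C@H]1C)C2(C)C)C(C(C)=C)C(C)=C | intermediate
6 | (3R)-1-[(tert-butyldimethylsilyl)oxy]-5-methyl-4-(prop-1-en-2-yl)hex-5-en-3-ol | CC(C)(C)[Si](C)(C)OCC[C@@H](O)C(C(C)=C)C(C)=C | intermediate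
7 | (3R)-5-methyl-4-(prop-1-en-2-yl)hex-5-ene-1,3-diol | OCC[C@@H](O)C(C(C)=C)C(C)=C | intermediate
8 | (3R)-3-hydroxy-5-methyl-4-(prop-1-en-2-yl)hex-5-enal | O=CC[C@@H](O)C(C(C)=C)C(C)=C | intermediate
9 | (3R)-3-hydroxy-5-methyl-4-(prop-1-en-2-yl)hex-5-enoic acid | OC(=O)C[C@@H](O)C(C(C)=C)C(C)=C | intermediate
10 | allyl (3R)-3-hydroxy-5-methyl-4-(prop-1-en-2-yl)hex-5-enoate | C=CCOC(=O)C[C@@H](O)C(C(C)=C)C(C)=C | intermediate
11 | dilithio alkoxide–enolate of 10 | [Li+].[Li+].C=CCO/C([O-])=C/[C@@H]([O-])C(C(C)=C)C(C)=C | intermediate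
12 | 1-allyl 4-tert-butyl (2S)-2-[(1S)-1-hydroxy-3-methyl-2-(prop-1-en-2-yl)but-3-en-1-yl]butanedioate | C=CCOC(=O)[C@@H](CC(=O)OC(C)(C)C)[C@@H](O)C(C(C)=C)C(C)=C | intermediate
13 | triethylsilyl ether of 12 | C=CCOC(=O)[C@@H](CC(=O)OC(C)(C)C)[C@@H](O[Si](CC)(CC)CC)C(C(C)=C)C(C)=C | intermediate
14 | (3S,4S,5R,6Z)-oxocin-2-one (eight-membered lactone) | O=C1[C@@H](CC(=O)OC(C)(C)C)[C@@H](O[Si](CC)(CC)CC)[C@H](C(C)=C)/C(C)=C\CO1 | intermediate
15 | (3S,4S,5R,6Z)-2-methylideneoxocine | C=C1[C@@H](CC(=O)OC(C)(C)C)[C@@H](O[Si](CC)(CC)CC)[C@H](C(C)=C)/C(C)=C\CO1 | intermediate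
16 | tert-butyl 2-[(1S,2S,3R,4S)-4-ethenyl-4-methyl-6-oxo-3-(prop-1-en-2-yl)-2-(triethylsilyloxy)cyclohexyl]acetate | C=C[C@]1(C)CC(=O)[C@@H](CC(=O)OC(C)(C)C)[C@@H](O[Si](CC)(CC)CC)[C@@H]1C(C)=C | intermediate
17 | 8β-hydroxy tert-butyl ester | C=C[C@]1(C)C[C@@H](O)[C@@H](CC(=O)OC(C)(C)C)[C@@H](O[Si](CC)(CC)CC)[C@@H]1C(C)=C | intermediate
18 | 6β-(triethylsilyloxy)-5βH,7αH,8αH-elema-1,3-dien-12,8-olide | C=C[C@]1(C)C[C@@H](OC2=O)[C@@H](C2)[C@@H](O[Si](CC)(CC)CC)[C@@H]1C(C)=C | intermediate
19 | lithium enolate of 18 | [Li+].C=C[C@]1(C)C[C@@H](OC2[O-])[C@@H](C=2)[C@@H](O[Si](CC)(CC)CC)[C@@H]1C(C)=C | intermediate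
20 | 11-(dimethylaminomethyl) lactone (convex-face adduct) | C=C[C@]1(C)C[C@@H](OC2=O)[C@@H]([C@H]2CN(C)C)[C@@H](O[Si](CC)(CC)CC)[C@@H]1C(C)=C | intermediate
21 | trimethylammonium iodide of 20 | C=C[C@]1(C)C[C@@H](OC2=O)[C@@H]([C@H]2C[N+](C)(C)C)[C@@H](O[Si](CC)(CC)CC)[C@@H]1C(C)=C.[I-] | intermediate
22 | 6β-(triethylsilyloxy)-5βH,7αH,8αH-elema-1,3,11(13)-trien-12,8-olide | C=C[C@]1(C)C[C@@H](OC2=O)[C@@H](C2=C)[C@@H](O[Si](CC)(CC)CC)[C@@H]1C(C)=C | intermediate
23 | lithium 8β-hydroxy-6β-(triethylsilyloxy)elema-1,3,11(13)-trien-12-oate | [Li+].C=C[C@]1(C)C[C@@H](O)[C@@H](C(=C)C([O-])=O)[C@@H](O[Si](CC)(CC)CC)[C@@H]1C(C)=C | intermediate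
24 | allyl 8β-hydroxy-6β-(triethylsilyloxy)-5βH,7αH-elema-1,3,11(13)-trien-12-oate | C=C[C@]1(C)C[C@@H](O)[C@@H](C(=C)C(=O)OCC=C)[C@@H](O[Si](CC)(CC)CC)[C@@H]1C(C)=C | intermediate
25 | methyl 3,4-O-isopropylidene-L-threonate | COC(=O)[C@H](O)[C@@H]1COC(C)(C)O1 | starting material
26 | methyl 2-[(4S)-2,2-dimethyl-1,3-dioxolan-4-yl]-2-oxoacetate | COC(=O)C(=O)[C@@H]1COC(C)(C)O1 | intermediate
27 | methyl 2-[(4R)-2,2-dimethyl-1,3-dioxolan-4-yl]prop-2-enoate | COC(=O)C(=C)[C@@H]1COC(C)(C)O1 | intermediate
28 | 2-[(4R)-2,2-dimethyl-1,3-dioxolan-4-yl]prop-2-enoic acid | OC(=O)C(=C)[C@@H]1COC(C)(C)O1 | intermediate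
29 | mixed anhydride of 28 with 2,4,6-trichlorobenzoic acid | O=C(OC(=O)c1c(Cl)cc(Cl)cc1Cl)C(=C)[C@@H]1COC(C)(C)O1 | intermediate
30 | O8-acylated allyl ester (acetonide, 6-O-triethylsilyl) | C=C[C@]1(C)C[C@@H](OC(=O)C(=C)[C@@H]2COC(C)(C)O2)[C@@H](C(=C)C(=O)OCC=C)[C@@H](O[Si](CC)(CC)CC)[C@@H]1C(C)=C | intermediate
31 | 15-hydroxy derivative of 30 | C=C[C@]1(C)C[C@@H](OC(=O)C(=C)[C@@H]2COC(C)(C)O2)[C@@H](C(=C)C(=O)OCC=C)[C@@H](O[Si](CC)(CC)CC)[C@@H]1C(=C)CO | intermediate
32 | allyl ester of the target | C=C[C@]1(C)C[C@@H](OC(=O)C(=C)[C@@H](O)CO)[C@@H](C(=C)C(=O)OCC=C)[C@@H](O)[C@@H]1C(=C)CO | intermediate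
33 | CNP0348657.6 | C=C[C@]1(C)C[C@@H](OC(=O)C(=C)[C@@H](O)CO)[C@@H](C(=C)C(=O)O)[C@@H](O)[C@@H]1C(=C)CO | target

**Step count**
- Total step count: 19.
- Longest linear sequence: 16 (steps 1–12 and 16–19).

**Steps most likely to fail**

1. **Step 9.** The transannular chair–chair array may be reached only at temperatures at which the exocyclic double bond migrates into the ring or C7 epimerises. The fallback sets out from 14 and returns at 16, with known chemistry throughout.
   - Methanolysis (K2CO3, MeOH) opens the lactone to the seco Z-allylic alcohol methyl ester F1.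
   - Johnson–Claisen rearrangement (MeC(OMe)3, cat. propionic acid, 140 °C) builds C9–C10 in the open chain and gives the quaternary diester F2. With H5 eclipsing the Z-CH2O group (A(1,3) strain), the ketene acetal should attack anti to the bulky C6 branch, which is the same C10 configuration.
   - Dieckmann cyclisation (KOtBu, THF) of C9 onto C8 gives the β-keto ester F3.
   - Krapcho demethoxycarbonylation (LiCl, wet DMSO, heat) returns to 16.

2. **Step 7.** Oligomerisation may overtake closure, because the allyl ester must leave its s-trans conformation, and discrimination between the two isopropenyl groups may be poor. The fallback sets out from 13 and returns at 15.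
   - The acyclic ester is methylenated first with Cp2Ti(μ-Cl)(μ-CH2)AlMe2 to the acyclic allyl vinyl ether F4, which has no ester conformational penalty.
   - The ring is then closed on the enol ether by metathesis at or below 40 °C with the second-generation Hoveyda–Grubbs catalyst (H2IMes)Cl2Ru=CH(2-iPrOC6H4), below the temperature of the open-chain [3,3] shift.

3. **Step 10.** Hydrogen may be delivered to the wrong face of C8, which gives an axial 8α-alcohol that cannot lactonise, or the ketyl may follow side reactions. The fallback sets out from 16 and returns at 18.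
   - Reduction with NaBH4 (MeOH, −20 °C) is used instead. Any 8β-alcohol lactonises directly to 18.
   - The 8α-alcohol tert-butyl ester F5 is converted (Me3SiOTf, 2,6-lutidine, then pH 7 buffer) into the 8α-hydroxy acid F6.
   - F6 closes under Mitsunobu conditions (PPh3, DIAD) with inversion at C8, so both epimers converge on 18.

**Further compounds**
F1 | step 9 | 4-tert-butyl 1-methyl (2S)-2-[(1S,2R,3Z)-5-hydroxy-3-methyl-2-(prop-1-en-2-yl)-1-(triethylsilyloxy)pent-3-en-1-yl]butanedioate | COC(=O)[C@@H](CC(=O)OC(C)(C)C)[C@@H](O[Si](CC)(CC)CC)[C@H](C(C)=C)/C(C)=C\CO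
F2 | step 9 | 4-tert-butyl 1-methyl (2S)-2-[(1S,2R,3S)-3-ethenyl-5-methoxy-3-methyl-5-oxo-2-(prop-1-en-2-yl)-1-(triethylsilyloxy)pentyl]butanedioate | C=C[C@](C)(CC(=O)OC)[C@@H](C(C)=C)[C@H](O[Si](CC)(CC)CC)[C@H](CC(=O)OC(C)(C)C)C(=O)OC
F3 | step 9 | 9-methoxycarbonyl derivative of 16 (enolisable C9) | C=C[C@]1(C)C(C(=O)OC)C(=O)[C@@H](CC(=O)OC(C)(C)C)[C@@H](O[Si](CC)(CC)CC)[C@@H]1C(C)=C
F4 | step 7 | acyclic allyl vinyl ether from 13 | C=CCOC(=C)[C@@H](CC(=O)OC(C)(C)C)[C@@H](O[Si](CC)(CC)CC)C(C(C)=C)C(C)=C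
F5 | step 10 | 8α-hydroxy tert-butyl ester (C8 epimer of 17) | C=C[C@]1(C)C[C@H](O)[C@@H](CC(=O)OC(C)(C)C)[C@@H](O[Si](CC)(CC)CC)[C@@H]1C(C)=C
F6 | step 10 | 8α-hydroxy acid | C=C[C@]1(C)C[C@H](O)[C@@H](CC(=O)O)[C@@H](O[Si](CC)(CC)CC)[C@@H]1C(C)=C
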